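## Retrosynthetic overview

1. Numbering: ring A = C1(OH)–C2–C3(Cl)–C4(Me, homoprenyl)–C5–C10(Me); ring B = C5–C6–C7=C8(C12 aldehyde)–C9(C11 aldehyde)–C10; β is the face of the C10 methyl. The strategy rests on the trans C5–C10 ring fusion with the adjacent C9 centre in ring B: once the alkene is moved from C7=C8 to C6=C7, ring B is a cyclohexene retron (diene C5–C8, dienophile C9=C10) and C1–C4 of ring A is the tether.
2. 26 ⇐ 25 ⇐ diol 24 ⇐ enal ester 23 ⇐ Δ6 adduct 20: oxidation-level changes at C11/C12 and one allylic shift of the alkene; the C1 silyl ether comes off last.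
3. 20 ⇐ acyclic triene ester 19 by an intramolecular Diels–Alder reaction that forms C5–C10 and C8–C9 and closes ring B (cycloadduct ring) and ring A (tether ring) together; no ring exists before this step.
4. 19 ⇐ β-chloro aldehyde 14 + iodo enoate 17 (C1–C10 bond, C1 carbinol); 14 ⇐ aldehyde 9 by α-chlorination (C3) and one-carbon homologation (C1).
5. 9 ⇐ triene 6 ⇐ geranyl phosphate 2 + dienylboronate 5 by copper-catalysed SN2′ substitution (C4 quaternary centre).

Key step: step 15

Assumption 1: the chiral carbene precursor of step 4 and the sulfonamide ligand of step 13 are specified by the configuration they must deliver (6R in 6, 4S in 18); both antipodes of each are equally accessible.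
Assumption 2: in step 7 the (2S,5S)-pyrrolidine is written because the (2R,5R) antipode is taken to give (S)-2-chloro aldehydes from unbranched aldehydes; the other antipode would be used if the first run showed the opposite sense.

## Route

Step 1
Reactants: 1 geraniol
Product: 2 geranyl diethyl phosphate
Conditions: ClP(O)(OEt)2, pyridine, DMAP (cat.), CH2Cl2, 0 °C
Reagents that add atoms: diethyl chlorophosphate CCOP(=O)(Cl)OCC
Why: Phosphorylation of the primary allylic alcohol installs the leaving group for the allylic substitution without touching the (E)-trisubstituted alkene, whose geometry later fixes the sense at C4.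

Step 2
Reactants: 3 (2E)-pent-2-en-4-yn-1-ol
Product: 4 tert-butyldimethylsilyl ether of 3
Conditions: TBSCl, imidazole, CH2Cl2, 0 → 23 °C
Reagents that add atoms: tert-butyldimethylsilyl chloride CC(C)(C)[Si](C)(C)Cl
Why: Silyl ether formation; a silyl group is chosen for the C12 oxygen because it ends up on a pentadienylic carbon and must pass the aluminium Lewis acid of step 15, where a benzyl-type ether would bind the acid and ionise.

Step 3
Reactants: 4 silyl ether of pentenynol
Product: 5 (2E,4E)-5-silyloxypenta-1,3-dienyl pinacol boronate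
Conditions: pinacolborane, Cp2Zr(H)Cl (5 mol %), Et3N (10 mol %), neat, 60 °C
Reagents that add atoms: pinacolborane CC1(C)OBOC1(C)C
Why: Zirconium-catalysed hydroboration of the terminal alkyne is a syn addition with boron on the terminal carbon, so the new alkene is E and the (E,E)-diene needed for the cycloaddition is in place.

Step 4
Reactants: 2 geranyl diethyl phosphate; 5 dienyl pinacol boronate
Product: 6 (2E,4E,6R)-6-ethenyl-6,10-dimethylundeca-2,4,9-trienyl silyl ether
Conditions: CuCl (10 mol %), chiral 1-aryl-3-(2-sulfonatophenyl)-4,5-diphenylimidazolinium zwitterion (12 mol %), NaOMe (1.5 equiv), THF, 22 → 50 °C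
Reagents that add atoms: none
Why: Copper–N-heterocyclic-carbene-catalysed enantioselective allylic substitution of a trisubstituted allylic phosphate with an alkenylboronate: methoxide moves the dienyl group from boron to monovalent copper, which attacks the γ-carbon (SN2′) and creates the C4 quaternary centre beside a new vinyl group, the chiral carbene choosing the alkene face (6R).

Step 5
Reactants: 6 triene silyl ether
Product: 8 (3R,4E,6E)-8-[(tert-butyldimethylsilyl)oxy]-3-methyl-3-(4-methylpent-3-en-1-yl)octa-4,6-dien-1-ol, via 9-alkyl-9-borabicyclononane 7 (not isolated)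
Conditions: 9-BBN (1.2 equiv), THF, 0 → 23 °C; then NaOH aq., 30 % H2O2, 0 °C
Reagents that add atoms: hydrogen peroxide OO (oxygen of 8); 9-borabicyclo[3.3.1]nonane B1C2CCCC1CCC2 (boron and ring of 7)
Why: Anti-Markovnikov hydroboration–oxidation; the bulky borane takes the monosubstituted vinyl group well ahead of the 1,2-disubstituted diene and the trisubstituted alkene, and C4 is not involved.

Step 6
Reactants: 8 primary alcohol
Product: 9 (3R,4E,6E)-8-[(tert-butyldimethylsilyl)oxy]-3-methyl-3-(4-methylpent-3-en-1-yl)octa-4,6-dienal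
Conditions: DMP, CH2Cl2, 0 → 23 °C
Reagents that add atoms: none
Why: Dess–Martin oxidation of a primary alcohol to the aldehyde under mild conditions; no stereocentre is α to the new carbonyl.

Step 7
Reactants: 9 aldehyde
Product: 10 (2R,3S,4E,6E)-2-chloro-8-[(tert-butyldimethylsilyl)oxy]-3-methyl-3-(4-methylpent-3-en-1-yl)octa-4,6-dienal
Conditions: NCS (1.2 equiv), (2S,5S)-2,5-diphenylpyrrolidine (20 mol %), CH2Cl2, 0 → 23 °C; short plug, used crude
Reagents that add atoms: N-chlorosuccinimide O=C1CCC(=O)N1Cl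
Why: Organocatalytic enamine α-chlorination of an aldehyde: the C2-symmetric pyrrolidine enamine is chlorinated on one face, which sets C3 (2R in 10) under catalyst control, and the quaternary C4 next to the new centre slows both a second chlorination and enolisation of the product.

Step 8
Reactants: 10 α-chloro aldehyde
Product: 11 (2E,4E,6S,7S)-7-chloro-6-methyl-6-(4-methylpent-3-en-1-yl)nona-2,4,8-trienyl silyl ether
Conditions: Ph3PCH3Br, KHMDS, THF, 0 °C; then 10, −78 → 0 °C
Reagents that add atoms: methyltriphenylphosphonium bromide C[P+](c1ccccc1)(c1ccccc1)c1ccccc1.[Br-]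
Why: Wittig methylenation replaces the C2 carbonyl oxygen by the C1 carbon; the only acidic hydrogen (C3–H) is flanked by C4, which bears no hydrogen, so neither epimerisation nor loss of HCl should compete at low temperature.

Step 9
Reactants: 11 allylic chloride
Product: 13 (3S,4S,5E,7E)-9-[(tert-butyldimethylsilyl)oxy]-3-chloro-4-methyl-4-(4-methylpent-3-en-1-yl)nona-5,7-dien-1-ol, via 9-alkyl-9-borabicyclononane 12 (not isolated)
Conditions: 9-BBN (1.3 equiv), THF, 0 → 23 °C; then NaBO3·4H2O, H2O, 23 °C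
Reagents that add atoms: sodium perborate [Na+].[Na+].O[B-]1(O)OO[B-](O)(O)OO1 (oxygen of 13); 9-borabicyclo[3.3.1]nonane B1C2CCCC1CCC2 (boron and ring of 12)
Why: Hydroboration–oxidation of the allylic chloride: the bulk of 9-BBN and of the neopentylic C3 puts boron on terminal C1 against the inductive pull of chlorine, and the near-neutral perborate oxidation avoids base-induced 1,3-elimination of the γ-chloro borane to a cyclopropane.

Step 10
Reactants: 13 chloro alcohol
Product: 14 (3S,4S,5E,7E)-9-[(tert-butyldimethylsilyl)oxy]-3-chloro-4-methyl-4-(4-methylpent-3-en-1-yl)nona-5,7-dienal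
Conditions: DMP, CH2Cl2, 0 °C; used at once
Reagents that add atoms: none
Why: Dess–Martin oxidation without added base, so that the β-chloro aldehyde does not lose HCl by E1cB elimination.

Step 11
Reactants: 15 methyl but-2-ynoate
Product: 16 methyl (2E)-3-(tributylstannyl)but-2-enoate
Conditions: Li[Bu3SnCu(SPh)] (from Bu3SnH, LDA, PhSCu), MeOH (1.7 equiv), THF, −100 → −78 °C
Reagents that add atoms: tributyltin hydride CCCC[SnH](CCCC)CCCC
Why: Stannylcupration of an ynoate is a syn addition, and protonation of the alkenylcopper by methanol at −100 °C before it can isomerise gives the kinetic (E)-β-stannyl enoate (tin trans to the ester).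

Step 12
Reactants: 16 stannyl enoate
Product: 17 methyl (2E)-3-iodobut-2-enoate
Conditions: I2, CH2Cl2, 0 °C
Reagents that add atoms: iodine II
Why: Iododestannylation of an alkenylstannane proceeds with retention of alkene geometry.

Step 13
Reactants: 14 β-chloro aldehyde; 17 iodo enoate
Product: 18 methyl (2E,4S,6S,7S,8E,10E)-12-[(tert-butyldimethylsilyl)oxy]-6-chloro-4-hydroxy-3,7-dimethyl-7-(4-methylpent-3-en-1-yl)dodeca-2,8,10-trienoate
Conditions: CrCl2 (4 equiv), N-[2-(4-isopropyl-4,5-dihydrooxazol-2-yl)-6-methylphenyl]methanesulfonamide (single antipode, 4.4 equiv), Et3N (4.4 equiv), NiCl2 (10 mol %), THF, 23 °C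
Reagents that add atoms: none
Why: Nozaki–Hiyama–Kishi reaction: zerovalent nickel inserts into the C–I bond, the alkenyl group passes to trivalent chromium with retention of the E geometry and adds 1,2 to the aldehyde, the chiral sulfonamide on chromium choosing the aldehyde face (4S, the future C1), while the amine is bound up in the chromium complex before the β-chloro aldehyde is added.

Step 14
Reactants: 18 allylic alcohol
Product: 19 methyl (2E,4S,6S,7S,8E,10E)-4,12-bis[(tert-butyldimethylsilyl)oxy]-6-chloro-3,7-dimethyl-7-(4-methylpent-3-en-1-yl)dodeca-2,8,10-trienoate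
Conditions: TBSOTf, 2,6-lutidine, CH2Cl2, −78 → 0 °C
Reagents that add atoms: tert-butyldimethylsilyl triflate CC(C)(C)[Si](C)(C)OS(=O)(=O)C(F)(F)F
Why: Silylation of the hindered secondary allylic alcohol with the silyl triflate; the bulky, non-chelating silyl ether at C1 is one of the control elements of step 15.

Step 15
Reactants: 19 acyclic triene ester
Product: 20 methyl 1α-silyloxy-8β-(silyloxymethyl)-3β-chloro-4β,10β-dimethyl-4α-(4-methylpent-3-en-1-yl)-5α-H-Δ6-octalin-9β-carboxylate (silyl = tert-butyldimethylsilyl, trans-fused)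
Conditions: Me2AlCl (2.0 equiv), CH2Cl2, −40 → 23 °C
Reagents that add atoms: none
Why: Me2AlCl binds the ester carbonyl and lowers the LUMO of the (E)-enoate C9=C10, which adds across the (E,E)-diene C5=C6–C7=C8 in a concerted, asynchronous [4+2] cycloaddition, the intramolecular Diels–Alder reaction of a deca-1,7,9-triene with a terminal ester that is the known entry to trans-octalins with an angular methyl. Ring B closes as the six-membered cycloadduct ring through the C5–C10 and C8–C9 bonds, and ring A closes at the same time as the six-membered tether ring (C1–C4 with C5 and C10) in a chair. Suprafacial addition carries the cis relation of the C10 methyl and the ester in the (E)-enoate into C10 and C9 (both β), the ester-endo transition state puts C5–H anti to the C10 methyl (trans fusion), and the E geometry of C7=C8 puts C12 cis to the ester at C8 (a centre erased in step 17). The face of addition is set by C1, C3 and C4 in the chair: the C1 silyloxy group lies axial, away from the endo ester at C9 (equatorial it would be syn-pentane to it), the C3 chloride lies equatorial, and at C4 the methyl rather than the longer chain takes the axial position syn to the C10 methyl. The step needs endo over exo selectivity and π-facial selectivity; Lewis-acid activation should strengthen the endo preference and let the reaction run cold enough for the chair preferences to decide the face.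

Step 16
Reactants: 20 bis-silyl cycloadduct
Product: 21 C12 primary alcohol (8β-hydroxymethyl), C1 silyl ether retained
Conditions: HF·pyridine, pyridine, THF, 0 °C
Reagents that add atoms: none
Why: Selective desilylation, the primary C12 silyl ether being cleaved far faster than the axial, neopentylic C1 silyl ether beside the quaternary C10; 21 is taken on directly to forestall lactonisation of the cis γ-hydroxy ester.

Step 17
Reactants: 21 hydroxy ester
Product: 23 Δ7 enal ester (C12 aldehyde on C8, C7=C8, 9β-CO2Me), via Δ6 8β-formyl ester 22 (not isolated)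
Conditions: DMP, CH2Cl2, 0 °C; then DBU (4 equiv), 0 → 23 °C
Reagents that add atoms: none
Why: Dess–Martin oxidation gives the C12 aldehyde and base-mediated isomerisation through its dienolate (deprotonation at C8, reprotonation at C6) moves the alkene into conjugation, while the C9 ester stays β because C9–H is much less acidic and the α epimer would be syn-diaxial to the C1 silyloxy group.

Step 18
Reactants: 23 enal ester
Product: 24 11,12-diol (9β-hydroxymethyl, 8-hydroxymethyl, C7=C8)
Conditions: iBu2AlH (DIBAL-H, 6 equiv), CH2Cl2, −78 → 0 °C; potassium sodium tartrate aq.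
Reagents that add atoms: none
Why: Hydride reduction (1,2) of the enal and of the ester to the diol; the alkyl chloride, the silyl ether and the alkenes are inert to this reagent.

Step 19
Reactants: 24 diol
Product: 25 C1 silyl ether of the target dialdehyde
Conditions: (COCl)2, DMSO, CH2Cl2, −78 °C; then Et3N, −78 → −30 °C
Reagents that add atoms: none
Why: Swern oxidation activates both hydroxyls before the base is added, so the 1,4-diol goes to the dialdehyde rather than to a lactol or lactone, and the cold amine step should leave the epimerisable C9 centre untouched.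

Step 20
Reactants: 25 silyl-protected dialdehyde
Product: 26 CNP0155449.1
Conditions: HF·pyridine, THF, 0 → 23 °C
Reagents that add atoms: none
Why: Fluoride-mediated desilylation under weakly acidic conditions frees the C1 hydroxyl without the base that would epimerise C9 or attack the enal.

## Compound list

1 | geraniol, (2E)-3,7-dimethylocta-2,6-dien-1-ol | CC(C)=CCC/C(C)=C/CO | starting material
2 | diethyl (2E)-3,7-dimethylocta-2,6-dien-1-yl phosphate | CC(C)=CCC/C(C)=C/COP(=O)(OCC)OCC | intermediate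
3 | (2E)-pent-2-en-4-yn-1-ol | C#C/C=C/CO | starting material
4 | tert-butyldimethyl[(2E)-pent-2-en-4-yn-1-yloxy]silane | C#C/C=C/CO[Si](C)(C)C(C)(C)C | intermediate
5 | tert-butyldimethyl{[(2E,4E)-5-(4,4,5,5-tetramethyl-1,3,2-dioxaborolan-2-yl)penta-2,4-dien-1-yl]oxy}silane | CC(C)(C)[Si](C)(C)OC/C=C/C=C/B1OC(C)(C)C(C)(C)O1 | intermediate
6 | tert-butyl{[(2E,4E,6R)-6-ethenyl-6,10-dimethylundeca-2,4,9-trien-1-yl]oxy}dimethylsilane | CC(C)=CCC[C@](/C=C/C=C/CO[Si](C)(C)C(C)(C)C)(C)C=C | intermediate
7 | 9-alkyl-9-borabicyclo[3.3.1]nonane from 6 (boron on the former vinyl terminus, quaternary centre as in 6) | CC(C)=CCC[C@](/C=C/C=C/CO[Si](C)(C)C(C)(C)C)(C)CCB1C2CCCC1CCC2 | intermediate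
8 | (3R,4E,6E)-8-[(tert-butyldimethylsilyl)oxy]-3-methyl-3-(4-methylpent-3-en-1-yl)octa-4,6-dien-1-ol | CC(C)=CCC[C@](/C=C/C=C/CO[Si](C)(C)C(C)(C)C)(C)CCO | intermediate
9 | (3R,4E,6E)-8-[(tert-butyldimethylsilyl)oxy]-3-methyl-3-(4-methylpent-3-en-1-yl)octa-4,6-dienal | CC(C)=CCC[C@](/C=C/C=C/CO[Si](C)(C)C(C)(C)C)(C)CC=O | intermediate
10 | (2R,3S,4E,6E)-2-chloro-8-[(tert-butyldimethylsilyl)oxy]-3-methyl-3-(4-methylpent-3-en-1-yl)octa-4,6-dienal | CC(C)=CCC[C@](/C=C/C=C/CO[Si](C)(C)C(C)(C)C)(C)[C@@H](Cl)C=O | intermediate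
11 | tert-butyl{[(2E,4E,6S,7S)-7-chloro-6-methyl-6-(4-methylpent-3-en-1-yl)nona-2,4,8-trien-1-yl]oxy}dimethylsilane | CC(C)=CCC[C@](/C=C/C=C/CO[Si](C)(C)C(C)(C)C)(C)[C@@H](Cl)C=C | intermediate
12 | 9-alkyl-9-borabicyclo[3.3.1]nonane from 11 (boron on the former vinyl terminus, stereocentres as in 11) | CC(C)=CCC[C@](/C=C/C=C/CO[Si](C)(C)C(C)(C)C)(C)[C@@H](Cl)CCB1C2CCCC1CCC2 | intermediate
13 | (3S,4S,5E,7E)-9-[(tert-butyldimethylsilyl)oxy]-3-chloro-4-methyl-4-(4-methylpent-3-en-1-yl)nona-5,7-dien-1-ol | CC(C)=CCC[C@](/C=C/C=C/CO[Si](C)(C)C(C)(C)C)(C)[C@@H](Cl)CCO | intermediate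
14 | (3S,4S,5E,7E)-9-[(tert-butyldimethylsilyl)oxy]-3-chloro-4-methyl-4-(4-methylpent-3-en-1-yl)nona-5,7-dienal | CC(C)=CCC[C@](/C=C/C=C/CO[Si](C)(C)C(C)(C)C)(C)[C@@H](Cl)CC=O | intermediate
15 | methyl but-2-ynoate | CC#CC(=O)OC | starting material
16 | methyl (2E)-3-(tributylstannyl)but-2-enoate | CCCC[Sn](CCCC)(CCCC)/C(C)=C/C(=O)OC | intermediate
17 | methyl (2E)-3-iodobut-2-enoate | I/C(C)=C/C(=O)OC | intermediate
18 | methyl (2E,4S,6S,7S,8E,10E)-12-[(tert-butyldimethylsilyl)oxy]-6-chloro-4-hydroxy-3,7-dimethyl-7-(4-methylpent-3-en-1-yl)dodeca-2,8,10-trienoate | CC(C)=CCC[C@](/C=C/C=C/CO[Si](C)(C)C(C)(C)C)(C)[C@@H](Cl)C[C@H](O)/C(C)=C/C(=O)OC | intermediate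
19 | methyl (2E,4S,6S,7S,8E,10E)-4,12-bis[(tert-butyldimethylsilyl)oxy]-6-chloro-3,7-dimethyl-7-(4-methylpent-3-en-1-yl)dodeca-2,8,10-trienoate | CC(C)=CCC[C@](/C=C/C=C/CO[Si](C)(C)C(C)(C)C)(C)[C@@H](Cl)C[C@H](O[Si](C)(C)C(C)(C)C)/C(C)=C/C(=O)OC | intermediate
20 | methyl 1α-[(tert-butyldimethylsilyl)oxy]-8β-{[(tert-butyldimethylsilyl)oxy]methyl}-3β-chloro-4β,10β-dimethyl-4α-(4-methylpent-3-en-1-yl)-5α-H-Δ6-octalin-9β-carboxylate (overview numbering) | CC(C)=CCC[C@]1(C)[C@@H](Cl)C[C@H](O[Si](C)(C)C(C)(C)C)[C@]2(C)[C@@H](C(=O)OC)[C@@H](CO[Si](C)(C)C(C)(C)C)C=C[C@@H]12 | intermediate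
21 | methyl 1α-[(tert-butyldimethylsilyl)oxy]-3β-chloro-8β-(hydroxymethyl)-4β,10β-dimethyl-4α-(4-methylpent-3-en-1-yl)-5α-H-Δ6-octalin-9β-carboxylate | CC(C)=CCC[C@]1(C)[C@@H](Cl)C[C@H](O[Si](C)(C)C(C)(C)C)[C@]2(C)[C@@H](C(=O)OC)[C@@H](CO)C=C[C@@H]12 | intermediate
22 | methyl 1α-[(tert-butyldimethylsilyl)oxy]-3β-chloro-8β-formyl-4β,10β-dimethyl-4α-(4-methylpent-3-en-1-yl)-5α-H-Δ6-octalin-9β-carboxylate | CC(C)=CCC[C@]1(C)[C@@H](Cl)C[C@H](O[Si](C)(C)C(C)(C)C)[C@]2(C)[C@@H](C(=O)OC)[C@@H](C=O)C=C[C@@H]12 | intermediate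
23 | methyl 1α-[(tert-butyldimethylsilyl)oxy]-3β-chloro-8-formyl-4β,10β-dimethyl-4α-(4-methylpent-3-en-1-yl)-5α-H-Δ7-octalin-9β-carboxylate | CC(C)=CCC[C@]1(C)[C@@H](Cl)C[C@H](O[Si](C)(C)C(C)(C)C)[C@]2(C)[C@@H](C(=O)OC)C(C=O)=CC[C@@H]12 | intermediate
24 | 1α-[(tert-butyldimethylsilyl)oxy]-3β-chloro-8,9β-bis(hydroxymethyl)-4β,10β-dimethyl-4α-(4-methylpent-3-en-1-yl)-5α-H-Δ7-octalin | CC(C)=CCC[C@]1(C)[C@@H](Cl)C[C@H](O[Si](C)(C)C(C)(C)C)[C@]2(C)[C@@H](CO)C(CO)=CC[C@@H]12 | intermediate
25 | 1-O-(tert-butyldimethylsilyl) ether of 26 | CC(C)=CCC[C@]1(C)[C@@H](Cl)C[C@H](O[Si](C)(C)C(C)(C)C)[C@]2(C)[C@@H](C=O)C(C=O)=CC[C@@H]12 | intermediate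
26 | CNP0155449.1, (1S,3S,4S,5R,9R,10S)-3-chloro-1-hydroxy-4,10-dimethyl-4-(4-methylpent-3-en-1-yl)-Δ7-octalin-8,9-dicarbaldehyde (overview numbering; 1α-OH, 3β-Cl, 9β-CHO, trans-fused) | CC(C)=CCC[C@]1(C)[C@@H](Cl)C[C@H](O)[C@]2(C)[C@@H](C=O)C(C=O)=CC[C@@H]12 | target

## Step count and risks

Total step count: 20. Longest linear sequence: 17 steps from (2E)-pent-2-en-4-yn-1-ol (steps 2–10, 13–20); the geraniol branch (step 1) joins at step 4 and the methyl but-2-ynoate branch (steps 11, 12) joins at step 13.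

Step 15 (key step). The β,β-disubstituted enoate may react too slowly at temperatures at which the Lewis acid leaves the silyl ethers and the chloride alone, and on warming the endo/exo and π-facial discrimination may fade. The fallback changes the dienophile to the enal, which is activated far more strongly. It sets out from 19: iBu2AlH (CH2Cl2, −78 °C) reduces the ester to the allylic alcohol F1; MnO2 (CH2Cl2, 23 °C) gives the trienal F2; Me2AlCl at −78 → −40 °C should close it through the same ester-position-endo chair transition state to the C9 aldehyde cycloadduct F3; Pinnick oxidation (NaClO2, NaH2PO4, 2-methyl-2-butene, t-BuOH/H2O) gives the carboxylic acid F4; TMSCHN2 in MeOH/toluene returns the methyl ester, so the fallback comes back to the route at 20.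

Step 7. Enamine formation and chlorination at the neopentylic aldehyde may be slow, and the catalyst may not override the neighbouring quaternary centre, so that C3 forms as a mixture or the chloro aldehyde epimerises. The fallback is auxiliary-controlled enolate chlorination and sets out from 9: Pinnick oxidation gives the acid F5; pivaloyl chloride/Et3N (THF, −20 °C) gives the mixed pivalic anhydride F6, which acylates lithiated (R)-4-benzyl-oxazolidin-2-one to the imide F7; the boron enolate (Bu2BOTf, iPr2NEt, CH2Cl2, −78 °C) is chlorinated by NCS on the face away from the benzyl group to give the (2R)-chloro imide F8; LiBH4 (Et2O, 1 equiv H2O, 0 °C) removes the auxiliary and gives the chlorohydrin F9; Dess–Martin oxidation returns the chloro aldehyde, so the fallback comes back at 10.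

Step 13. Ligand control over the aldehyde face may be incomplete with this β-chloro aldehyde, and the amine needed to form the chromium sulfonamide complex may cause loss of HCl from it. The fallback makes the C1 centre by ketone reduction and sets out from 14 and 17: the ligand-free Nozaki–Hiyama–Kishi coupling (CrCl2, NiCl2 cat., DMSO, 23 °C) gives 18 together with its C1 epimer F10; Dess–Martin oxidation of the mixture gives the single enone F11; Corey–Bakshi–Shibata reduction with (R)-2-methyl-CBS-oxazaborolidine and BH3·SMe2 (THF, −40 °C), the alkenyl group acting as the large substituent, should deliver hydride to the face that gives the 4S alcohol, so the fallback comes back at 18.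

## Further compounds

F1 | step 15 | (2E,4S,6S,7S,8E,10E)-4,12-bis[(tert-butyldimethylsilyl)oxy]-6-chloro-3,7-dimethyl-7-(4-methylpent-3-en-1-yl)dodeca-2,8,10-trien-1-ol | CC(C)=CCC[C@](/C=C/C=C/CO[Si](C)(C)C(C)(C)C)(C)[C@@H](Cl)C[C@H](O[Si](C)(C)C(C)(C)C)/C(C)=C/CO
F2 | step 15 | (2E,4S,6S,7S,8E,10E)-4,12-bis[(tert-butyldimethylsilyl)oxy]-6-chloro-3,7-dimethyl-7-(4-methylpent-3-en-1-yl)dodeca-2,8,10-trienal | CC(C)=CCC[C@](/C=C/C=C/CO[Si](C)(C)C(C)(C)C)(C)[C@@H](Cl)C[C@H](O[Si](C)(C)C(C)(C)C)/C(C)=C/C=O
F3 | step 15 | 9β-carbaldehyde analogue of 20 (CHO in place of CO2Me) | CC(C)=CCC[C@]1(C)[C@@H](Cl)C[C@H](O[Si](C)(C)C(C)(C)C)[C@]2(C)[C@@H](C=O)[C@@H](CO[Si](C)(C)C(C)(C)C)C=C[C@@H]12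
F4 | step 15 | 9β-carboxylic acid analogue of 20 (CO2H in place of CO2Me) | CC(C)=CCC[C@]1(C)[C@@H](Cl)C[C@H](O[Si](C)(C)C(C)(C)C)[C@]2(C)[C@@H](C(=O)O)[C@@H](CO[Si](C)(C)C(C)(C)C)C=C[C@@H]12
F5 | step 7 | (3R,4E,6E)-8-[(tert-butyldimethylsilyl)oxy]-3-methyl-3-(4-methylpent-3-en-1-yl)octa-4,6-dienoic acid | CC(C)=CCC[C@](/C=C/C=C/CO[Si](C)(C)C(C)(C)C)(C)CC(=O)O
F6 | step 7 | mixed anhydride of F5 with pivalic acid | CC(C)=CCC[C@](/C=C/C=C/CO[Si](C)(C)C(C)(C)C)(C)CC(=O)OC(=O)C(C)(C)C
F7 | step 7 | (4R)-4-benzyl-3-[(3R,4E,6E)-8-[(tert-butyldimethylsilyl)oxy]-3-methyl-3-(4-methylpent-3-en-1-yl)octa-4,6-dienoyl]oxazolidin-2-one | CC(C)=CCC[C@](/C=C/C=C/CO[Si](C)(C)C(C)(C)C)(C)CC(=O)N1[C@H](Cc2ccccc2)COC1=O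
F8 | step 7 | (4R)-4-benzyl-3-[(2R,3S,4E,6E)-2-chloro-8-[(tert-butyldimethylsilyl)oxy]-3-methyl-3-(4-methylpent-3-en-1-yl)octa-4,6-dienoyl]oxazolidin-2-one | CC(C)=CCC[C@](/C=C/C=C/CO[Si](C)(C)C(C)(C)C)(C)[C@@H](Cl)C(=O)N1[C@H](Cc2ccccc2)COC1=O
F9 | step 7 | (2R,3S,4E,6E)-2-chloro-8-[(tert-butyldimethylsilyl)oxy]-3-methyl-3-(4-methylpent-3-en-1-yl)octa-4,6-dien-1-ol | CC(C)=CCC[C@](/C=C/C=C/CO[Si](C)(C)C(C)(C)C)(C)[C@@H](Cl)CO
F10 | step 13 | (4R) epimer of 18, methyl (2E,4R,6S,7S,8E,10E)-12-[(tert-butyldimethylsilyl)oxy]-6-chloro-4-hydroxy-3,7-dimethyl-7-(4-methylpent-3-en-1-yl)dodeca-2,8,10-trienoate | CC(C)=CCC[C@](/C=C/C=C/CO[Si](C)(C)C(C)(C)C)(C)[C@@H](Cl)C[C@@H](O)/C(C)=C/C(=O)OC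
F11 | step 13 | methyl (2E,6S,7S,8E,10E)-12-[(tert-butyldimethylsilyl)oxy]-6-chloro-3,7-dimethyl-7-(4-methylpent-3-en-1-yl)-4-oxododeca-2,8,10-trienoate | CC(C)=CCC[C@](/C=C/C=C/CO[Si](C)(C)C(C)(C)C)(C)[C@@H](Cl)CC(=O)/C(C)=C/C(=O)OC
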